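**Retrosynthetic overview**
1. Removing the two benzyl ethers and the single acetyl group leads back to symmetric O,O'-dibenzylatromentin. All four ring oxygens of its dianion are equivalent, so one acetyl group can give only one product.
2. Enabling feature: the six quinone ring carbons are two identical three-carbon units C(aryl)–C(=O)–C(–O) joined head to tail. Each unit is an arylpyruvic acid skeleton (benzylic carbon as donor, carboxyl carbon as acceptor). The 2,5-dihydroxy-1,4-benzoquinone is the tautomer of the cyclohexane-1,2,4,5-tetraone that a double Claisen condensation delivers, so no redox step is needed.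
3. Key disconnection: both C(aryl)=C(–O) ring bonds are cut at once, giving two molecules of (Z)-5-[4-(benzyloxy)benzylidene]-2,2-dimethyl-1,3-dioxolan-4-one. Its temporary ring hides the keto carbon as an enol acetal (no aldol acceptor), activates the carboxyl carbon, and leaves as acetone in the key step itself.
4. The monomer comes from 4-(benzyloxy)benzaldehyde and glycolic acid acetonide by aldol addition and dehydration.
5. Ring order: the aryl rings and the dioxolanone ring are bought. The quinone ring is the only ring made (step 3), and both dioxolanone rings are opened in that step.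

Key step: step 3

Remark: the target has no stereocentre and no stereogenic double bond; quinones are drawn as one tautomer; 1 and 2 are taken as commercial.

**Step 1**
Reactants: 1 4-(benzyloxy)benzaldehyde; 2 2,2-dimethyl-1,3-dioxolan-4-one (glycolic acid acetonide)
Product: 3 5-{[4-(benzyloxy)phenyl](hydroxy)methyl}-2,2-dimethyl-1,3-dioxolan-4-one (racemic, syn/anti mixture)
Conditions: LiN(iPr)2 (LDA, commercial solution, 1.1 equiv), THF, −78 °C; 2 added, 1 added after 10 min, −78 °C; AcOH quench at −78 °C
Reagents that add atoms: none
Why: Aldol addition of the lithium enolate of a 1,3-dioxolan-4-one to a non-enolisable aromatic aldehyde; the two new stereocentres form without control, which is harmless because step 2 erases both.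

**Step 2**
Reactants: 3 aldol adduct
Product: 5 (Z)-5-[4-(benzyloxy)benzylidene]-2,2-dimethyl-1,3-dioxolan-4-one, via benzylic mesylate 4 (not isolated)
Conditions: MsCl (1.2 equiv), Et3N (1.5 equiv), CH2Cl2, 0 °C; then DBU (1.5 equiv), 0 °C to rt
Reagents that add atoms: none
Why: Mesylation followed by E1cB-type β-elimination (aldol dehydration) should work because the hydrogen next to the lactone carbonyl is acidic and the p-alkoxybenzylic mesylate leaves readily; the conjugated Z alkene (aryl anti to the carbonyl) is the thermodynamic product, and its geometry is lost again in step 3.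

**Step 3**
Reactants: 5 (Z)-5-[4-(benzyloxy)benzylidene]-2,2-dimethyl-1,3-dioxolan-4-one (two molecules)
Product: 8 2,5-bis[4-(benzyloxy)phenyl]-3,6-dihydroxycyclohexa-2,5-diene-1,4-dione (O,O'-dibenzylatromentin), via sodium enolate 6 (not isolated), via linear trioxo ester 7 (not isolated)
Conditions: solid NaOMe (0.50 equiv), THF, 0 °C to 45 °C, slow N2 stream, until 5 is consumed; then solid NaOMe (1.0 equiv), 60 °C; poured into cold 1 M HCl
Reagents that add atoms: none
Why: Proposed new method: each methoxide of the first charge is used up by one molecule of 5, which opens at the lactone carbonyl with loss of acetone to enolate 6, so the other half of 5 remains as a neutral acyl donor; the benzylic carbon of 6 attacks that lactone carbonyl (first C–C bond, second acetone lost) to give 7, and after the second base charge the terminal benzylic enolate carbon of 7 attacks the methyl ester (second C–C bond) and expels the methoxide that started the sequence. The closest known reaction types are the C-acylation of ester enolates by 5-ylidene-1,3-dioxolan-4-ones with release of the ketone, the Claisen and Dieckmann condensations, the base-induced head-to-tail cyclodimerisation of biacetyl to 2,5-dimethyl-1,4-benzoquinone, and the base-induced rearrangement of isomeric pyrandione enol lactones to 2,5-diaryl-3,6-dihydroxybenzoquinones, which runs through an ester of type 7; the self-union of two arylpyruvate units in this sense has not been shown. The only ring closed is the six-membered carbocycle, in the favoured 6-(enolendo)-exo-trig mode, and the resulting cyclohexane-1,2,4,5-tetraone tautomerises at once to the dihydroxyquinone, whose doubly vinylogous carboxylate dianion is the thermodynamic sink that pulls the reversible steps forward. No stereocentre is created, and the Z geometry of 5 disappears in the enolates. The step needs Claisen acylation instead of the aldol–lactonisation that free arylpyruvates prefer, and this is secured because the keto carbon is never a free carbonyl while monomer is present: it is an enol acetal carbon in 5 and an enolate carbon in 6. Head-to-tail regiochemistry follows from the single donor and single acceptor carbon per unit, O-acylation gives only enol esters or lactones that methoxide reopens whereas C-acylation is fixed by deprotonation, and ring closure of 7 should outrun chain growth because it is intramolecular and no 5 is left when the second base charge is added.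

**Step 4**
Reactants: 8 O,O'-dibenzylatromentin
Product: 9 2,5-bis[4-(benzyloxy)phenyl]-4-hydroxy-3,6-dioxocyclohexa-1,4-dien-1-yl acetate
Conditions: Et3N (2.2 equiv), CH2Cl2, −20 °C; Ac2O (1.0 equiv, slow addition), −20 to 0 °C; cold 0.5 M HCl wash
Reagents that add atoms: acetic anhydride, CC(=O)OC(C)=O
Why: O-acylation of a vinylogous carboxylate: only one monoacetate is possible because all four ring oxygens of the dianion of 8 are equivalent, and the dianion is a far better nucleophile than the acetoxy-deactivated monoanion of 9, so one equivalent of Ac2O should favour mono- over diacetylation.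

**Step 5**
Reactants: 9 monoacetate
Product: 11 4-hydroxy-2,5-bis(4-hydroxyphenyl)-3,6-dioxocyclohexa-1,4-dien-1-yl acetate (2-O-acetylatromentin, target), via leuco triol 10 (not isolated)
Conditions: H2 (1 atm), Pd/C (10 wt% Pd on carbon), EtOAc/THF, rt; N2 purge; then air over the same Pd/C, rt; filtration
Reagents that add atoms: none
Why: Catalytic hydrogenolysis of the aryl benzyl ethers, with concurrent quinone reduction, is followed by aerobic reoxidation of the hydroquinone; in 10 the four oxygen positions of the central ring are equivalent, so an acetyl shift between neighbours is degenerate, and only the free para pair of hydroxyls can become the quinone carbonyls, which gives the target.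

**Compound list**
1 | 4-(benzyloxy)benzaldehyde | O=Cc1ccc(OCc2ccccc2)cc1 | starting material
2 | 2,2-dimethyl-1,3-dioxolan-4-one | CC1(C)OCC(=O)O1 | starting material
3 | 5-{[4-(benzyloxy)phenyl](hydroxy)methyl}-2,2-dimethyl-1,3-dioxolan-4-one (racemic, syn/anti mixture) | CC1(C)OC(C(O)c2ccc(OCc3ccccc3)cc2)C(=O)O1 | intermediate
4 | [4-(benzyloxy)phenyl](2,2-dimethyl-5-oxo-1,3-dioxolan-4-yl)methyl methanesulfonate (diastereomer mixture) | CC1(C)OC(C(OS(C)(=O)=O)c2ccc(OCc3ccccc3)cc2)C(=O)O1 | intermediate
5 | (Z)-5-[4-(benzyloxy)benzylidene]-2,2-dimethyl-1,3-dioxolan-4-one | O=C1OC(C)(C)O/C1=C\c1ccc(OCc2ccccc2)cc1 | intermediate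
6 | sodium (Z)-1-[4-(benzyloxy)phenyl]-3-methoxy-3-oxoprop-1-en-2-olate | COC(=O)/C([O-])=C/c1ccc(OCc2ccccc2)cc1.[Na+] | intermediate
7 | methyl 3,6-bis[4-(benzyloxy)phenyl]-2,4,5-trioxohexanoate (present as its sodium enolate, C3 configurationally labile) | COC(=O)C(=O)C(c1ccc(OCc2ccccc2)cc1)C(=O)C(=O)Cc1ccc(OCc2ccccc2)cc1 | intermediate
8 | 2,5-bis[4-(benzyloxy)phenyl]-3,6-dihydroxycyclohexa-2,5-diene-1,4-dione | O=C1C(O)=C(c2ccc(OCc3ccccc3)cc2)C(=O)C(O)=C1c1ccc(OCc2ccccc2)cc1 | intermediate
9 | 2,5-bis[4-(benzyloxy)phenyl]-4-hydroxy-3,6-dioxocyclohexa-1,4-dien-1-yl acetate | CC(=O)OC1=C(c2ccc(OCc3ccccc3)cc2)C(=O)C(O)=C(c2ccc(OCc3ccccc3)cc2)C1=O | intermediate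
10 | 2,4,5-trihydroxy-3,6-bis(4-hydroxyphenyl)phenyl acetate | CC(=O)Oc1c(O)c(-c2ccc(O)cc2)c(O)c(O)c1-c1ccc(O)cc1 | intermediate
11 | 4-hydroxy-2,5-bis(4-hydroxyphenyl)-3,6-dioxocyclohexa-1,4-dien-1-yl acetate | CC(=O)OC1=C(c2ccc(O)cc2)C(=O)C(O)=C(c2ccc(O)cc2)C1=O | target

**Step count**
Total steps: 5. Longest linear sequence: 5 (1 → 3 → 5 → 8 → 9 → 11).

**Steps most likely to fail**

Step 3 (proposed new method).
- What may go wrong: acylation of the stabilised enolate by the dioxolanone may be sluggish. The enolate may be captured by the liberated acetone (aldol addition followed by lactonisation). O-acylation may persist. The linear intermediate may undergo retro-Claisen cleavage before it closes.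
- Fallback: known chemistry that makes the two bonds one after the other between two differentiated halves; it sets out from 5 and comes back at 8. One portion of 5 is opened with NaOMe (1.0 equiv, MeOH/THF, 0 °C) and poured into cold dilute HCl to give methyl 3-[4-(benzyloxy)phenyl]-2-oxopropanoate F1. A second portion is hydrolysed (LiOH, THF/H2O, then HCl) to 3-[4-(benzyloxy)phenyl]-2-oxopropanoic acid F2. This acid is capped with Ac2O/pyridine as (Z)-2-acetoxy-3-[4-(benzyloxy)phenyl]acrylic acid F3, which (COCl)2 and catalytic DMF convert into (Z)-2-acetoxy-3-[4-(benzyloxy)phenyl]acryloyl chloride F4. The magnesium enolate of F1 (MgCl2, Et3N, MeCN, 0 °C) is then C-acylated by F4, the soft-enolisation acylation used for 1,3-dicarbonyl compounds. This should give the isolable methyl (Z)-5-acetoxy-3,6-bis[4-(benzyloxy)phenyl]-2,4-dioxohex-5-enoate F5. NaOMe in MeOH/THF finally removes the enol acetate and closes the ring by Dieckmann condensation to 8.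

Step 4.
- What may go wrong: acetylation may spread statistically over none, one and two positions. Acetyl groups may exchange between quinone oxygens. The labile vinylogous anhydride may hydrolyse during work-up or chromatography.
- Fallback: subtractive instead of additive desymmetrisation; it sets out from 8 and comes back at 9. Exhaustive acetylation (Ac2O, pyridine, rt) should give neutral, easily purified 2,5-diacetoxy-3,6-bis[4-(benzyloxy)phenyl]-1,4-benzoquinone F6. One equivalent of LiOH in THF/H2O at 0 °C then removes one acetyl group. The anion formed by the first cleavage protects the second acetoxy group by charge and electron donation. Attack at the acyl carbon or at the ring carbon leads to the same product.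

Step 5.
- What may go wrong: the acetyl group may be lost or transferred at the electron-rich leuco stage. Benzyl cleavage may be incomplete. The aerobic reoxidation may over-oxidise the product.
- Fallback: reversed order of events; it sets out from 8 and comes back at 11. Hydrogenolysis of 8 (H2, Pd/C, THF) should give leucoatromentin F7, and air oxidises this in the same flask to atromentin F8. Et3N (2.0 equiv) then deprotonates only the two quinone hydroxyls, which are several pK units more acidic than the phenols. Ac2O (1.0 equiv, THF/DMF, −20 °C, no acyl-transfer catalyst) acetylates one of the equivalent anionic oxygens while the neutral phenols stay untouched.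

**Further compounds**
F1 | step 3 | methyl 3-[4-(benzyloxy)phenyl]-2-oxopropanoate | COC(=O)C(=O)Cc1ccc(OCc2ccccc2)cc1
F2 | step 3 | 3-[4-(benzyloxy)phenyl]-2-oxopropanoic acid | OC(=O)C(=O)Cc1ccc(OCc2ccccc2)cc1
F3 | step 3 | (Z)-2-acetoxy-3-[4-(benzyloxy)phenyl]acrylic acid | CC(=O)O/C(C(=O)O)=C\c1ccc(OCc2ccccc2)cc1
F4 | step 3 | (Z)-2-acetoxy-3-[4-(benzyloxy)phenyl]acryloyl chloride | CC(=O)O/C(C(=O)Cl)=C\c1ccc(OCc2ccccc2)cc1
F5 | step 3 | methyl (Z)-5-acetoxy-3,6-bis[4-(benzyloxy)phenyl]-2,4-dioxohex-5-enoate | COC(=O)C(=O)C(c1ccc(OCc2ccccc2)cc1)C(=O)/C(OC(C)=O)=C/c1ccc(OCc2ccccc2)cc1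
F6 | step 4 | 2,5-diacetoxy-3,6-bis[4-(benzyloxy)phenyl]-1,4-benzoquinone | CC(=O)OC1=C(c2ccc(OCc3ccccc3)cc2)C(=O)C(OC(C)=O)=C(c2ccc(OCc3ccccc3)cc2)C1=O
F7 | step 5 | leucoatromentin, 3,6-bis(4-hydroxyphenyl)benzene-1,2,4,5-tetrol | Oc1ccc(cc1)-c1c(O)c(O)c(-c2ccc(O)cc2)c(O)c1O
F8 | step 5 | atromentin, 2,5-dihydroxy-3,6-bis(4-hydroxyphenyl)-1,4-benzoquinone | O=C1C(O)=C(c2ccc(O)cc2)C(=O)C(O)=C1c1ccc(O)cc1
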